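**Retrosynthetic overview**
1. The target is (2S)-naringenin joined through C3'–C3''' to (2R,3R)-aromadendrin. Both C2 centres have the same spatial sense, so 16 is traced back (hydrogenolysis, then one trans C3-hydroxylation by Rubottom oxidation) to the C2-symmetric hexabenzyl (2S,2''S)-biflavanone 11.
2. Key disconnection, made in both units at once: C2–C3 and C4–C4a of ring C, by an oxidative two-directional [4+2] annulation of bis(benzyl aryl ether) 7 (O1–C2 already in place) with ketene diethyl acetal 8 as the C3–C4 unit.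
3. Enabling feature: C2 is benzylic to ring B and para to its oxygen O4', so hydride abstraction gives a stabilised O1=C2 oxocarbenium ion; O1 sits on the phloroglucinol ring A, whose C4a (ortho to O1 and O5, para to O7) is a strong carbon nucleophile placed for six-membered closure, and the two carbons ortho to O1 are equivalent.
4. 7 comes from 3-bromo-4-hydroxybenzaldehyde 1: benzylation, borylative homocoupling (C3'–C3''' biaryl bond), reduction, double Mitsunobu etherification with 3,5-bis(benzyloxy)phenol 6.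
5. Ring order: the two rings B are joined first, the rings A are attached through O1, both rings C are closed together in the key step; the C3 hydroxyl is added last before deprotection.

Key step: step 5

Remark: 6 and 8 are taken as commercial; the hand of the squaramide catalyst that leads to Si-face attack (2S) is to be fixed on a monomeric model ether; (2S) in a flavanone unit and (2R) in a 3-hydroxyflavanone unit denote the same spatial arrangement at C2.

**Route**

Step 1
Reactants: 1 3-bromo-4-hydroxybenzaldehyde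
Product: 2 4-(benzyloxy)-3-bromobenzaldehyde
Conditions: BnBr, K2CO3, DMF, rt
Reagents that add atoms: benzyl bromide BrCc1ccccc1
Why: Williamson ether synthesis on the acidic phenol installs the ring B benzyl ether, which is removable at the end by hydrogenolysis and later acts as the para donor that activates the benzylic position.

Step 2
Reactants: 2 4-(benzyloxy)-3-bromobenzaldehyde (two molecules)
Product: 4 6,6'-bis(benzyloxy)biphenyl-3,3'-dicarbaldehyde, via arylboronic ester 3 (not isolated)
Conditions: B2pin2 (0.55 equiv), PdCl2(dppf) (5 mol %), K2CO3, DMSO/H2O, 80 °C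
Reagents that add atoms: bis(pinacolato)diboron CC1(C)OB(OC1(C)C)B1OC(C)(C)C(C)(C)O1 (its atoms stand only in 3)
Why: One-pot Miyaura borylation/Suzuki–Miyaura homocoupling should turn half of 2 into boronate 3, which couples with the remaining bromide to forge the C3'–C3''' biaryl bond while the aldehydes stay intact; no stereocentre is formed and the biaryl axis is not configurationally stable.

Step 3
Reactants: 4 6,6'-bis(benzyloxy)biphenyl-3,3'-dicarbaldehyde
Product: 5 [6,6'-bis(benzyloxy)biphenyl-3,3'-diyl]dimethanol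
Conditions: NaBH4, THF/MeOH, 0 °C
Reagents that add atoms: none
Why: Borohydride reduction of the two aryl aldehydes should give the primary benzylic alcohols without touching the benzyl ethers.

Step 4
Reactants: 5 [6,6'-bis(benzyloxy)biphenyl-3,3'-diyl]dimethanol; 6 3,5-bis(benzyloxy)phenol (two molecules)
Product: 7 3,3'-bis{[3,5-bis(benzyloxy)phenoxy]methyl}-6,6'-bis(benzyloxy)biphenyl
Conditions: PPh3, DIAD, THF, 0 °C to rt
Reagents that add atoms: none
Why: A two-fold Mitsunobu etherification should O-alkylate the acidic phenol 6 with the activated primary benzylic alcohols under neutral conditions, which avoids the labile para-alkoxybenzyl halides and places ring A on O1 of both future chromanone units.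

Step 5
Reactants: 7 3,3'-bis{[3,5-bis(benzyloxy)phenoxy]methyl}-6,6'-bis(benzyloxy)biphenyl; 8 1,1-diethoxyethene (two molecules)
Product: 11 hexa-O-benzyl (2S,2''S)-3',3'''-binaringenin, via bis(DDQH acetal) 9 (not isolated), via bis(diethyl ketal) 10 (not isolated)
Conditions: DDQ (2.1 equiv), 4 Å MS, CH2Cl2, rt; then chiral arylpyrrolidine squaramide hydrogen-bond donor (20 mol %), 8 (6 equiv), CH2Cl2/t-BuOMe, –78 to –40 °C; then 1 M aq HCl, THF, 0 °C
Reagents that add atoms: DDQ O=C1C(Cl)=C(Cl)C(=O)C(C#N)=C1C#N (its atoms stand only in 9); water O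
Why: Proposed new method: DDQ should abstract hydride from each CH2 that is benzylic to ring B and para to its benzyloxy group and park the two O1=C2 aryl oxocarbenium ions as DDQH acetals 9; the squaramide then binds the DDQH anion and re-ionises 9 at low temperature, ketene acetal 8 adds through its CH2 carbon to C2 (C2–C3), and the resulting C4 dialkoxycarbenium ion is trapped by C4a of ring A (C4–C4a) to give ketal 10, which aqueous acid hydrolyses to the ketone. The closest known reaction types are the cationic [4+2] annulation of aryl oxocarbenium ions with alkenes (oxa-Povarov reaction), the DDQ-mediated oxidative coupling of para-alkoxybenzyl ethers with π-nucleophiles and the hydrogen-bond-donor anion-binding catalysis of enantioselective ketene acetal additions to oxocarbenium ions; new are their combination, the ketene acetal as two-carbon partner and the two-directional use. Each ring C closes by intramolecular Friedel–Crafts attack of the arene carbon C4a on the C4 carbenium ion, a 6-exo-trig closure at the cationic carbon that completes a stepwise [4+2] annulation of the C2=O1–C8a=C4a heterodiene with the C3=C4 unit of 8. Each C2 stereocentre is set in the C2–C3 bond-forming step by the chiral squaramide-bound counter-anion, which has to guide 8 to the Si face of C2 (2S); because the two events are independent and catalyst-controlled, the C2-symmetric (2S,2''S) isomer should be enriched at the expense of the meso (2S,2''R) isomer, which is separable. The step needs chemoselectivity for addition of 8 over arylation of the cation by a ring A of another molecule, which the far higher π-nucleophilicity of a ketene acetal secures, and regioselective ring closure, which ring A itself secures: its two carbons ortho to O1 are equivalent and each is also ortho or para to the other two oxygens, while the para carbon cannot reach C4.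

Step 6
Reactants: 11 hexa-O-benzyl (2S,2''S)-3',3'''-binaringenin
Product: 12 mono(triethylsilyl enol ether) of 11
Conditions: TESOTf (1.0 equiv), Et3N, CH2Cl2, –78 to –20 °C; chromatography on Et3N-treated silica
Reagents that add atoms: triethylsilyl trifluoromethanesulfonate CC[Si](CC)(CC)OS(=O)(=O)C(F)(F)F
Why: Soft enolisation with a silyl triflate and an amine should convert one ketone into its enol ether; the two flavanone units of C2-symmetric 11 are homotopic, so monosilylation needs only conversion control and no site selectivity, unreacted 11 and hydrolysed bis(enol ether) are recycled, and C2 is not touched.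

Step 7
Reactants: 12 mono(triethylsilyl enol ether) of 11
Product: 15 hexa-O-benzyl naringenin-(3'→3''')-aromadendrin, via silyloxy oxirane 13 (not isolated), via 3-silyloxy ketone 14 (not isolated)
Conditions: DMDO (1.1 equiv), acetone/CH2Cl2, –78 to –30 °C; then 1 M aq HCl, THF, 0 °C
Reagents that add atoms: dimethyldioxirane CC1(C)OO1
Why: In this Rubottom oxidation DMDO should epoxidise the electron-rich enol ether on the face anti to the C2 aryl group, and silyl migration followed by acid cleavage then gives the 2,3-trans (2R,3R) hydroxy ketone, so the existing C2 centre controls the new C3 centre.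

Step 8
Reactants: 15 hexa-O-benzyl naringenin-(3'→3''')-aromadendrin
Product: 16 naringenin-(3'→3''')-aromadendrin (CNP0201582.1)
Conditions: H2 (1 atm), Pd/C, THF/MeOH, rt
Reagents that add atoms: none
Why: Catalytic hydrogenolysis should remove the six benzyl ethers under neutral conditions, which leaves the aryl ketones, the C2–O1 bonds and all three stereocentres untouched.

**Compound list**
1 | 3-bromo-4-hydroxybenzaldehyde | O=Cc1ccc(O)c(Br)c1 | starting material
2 | 4-(benzyloxy)-3-bromobenzaldehyde | O=Cc1ccc(OCc2ccccc2)c(Br)c1 | intermediate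
3 | 4-(benzyloxy)-3-(4,4,5,5-tetramethyl-1,3,2-dioxaborolan-2-yl)benzaldehyde | O=Cc1ccc(OCc2ccccc2)c(B2OC(C)(C)C(C)(C)O2)c1 | intermediate
4 | 6,6'-bis(benzyloxy)biphenyl-3,3'-dicarbaldehyde | O=Cc1ccc(OCc2ccccc2)c(-c2cc(C=O)ccc2OCc2ccccc2)c1 | intermediate
5 | [6,6'-bis(benzyloxy)biphenyl-3,3'-diyl]dimethanol | OCc1ccc(OCc2ccccc2)c(-c2cc(CO)ccc2OCc2ccccc2)c1 | intermediate
6 | 3,5-bis(benzyloxy)phenol | Oc1cc(OCc2ccccc2)cc(OCc2ccccc2)c1 | starting material
7 | 3,3'-bis{[3,5-bis(benzyloxy)phenoxy]methyl}-6,6'-bis(benzyloxy)biphenyl | C(Oc1cc(OCc2ccccc2)cc(OCc2ccccc2)c1)c1ccc(OCc2ccccc2)c(-c2cc(COc3cc(OCc4ccccc4)cc(OCc4ccccc4)c3)ccc2OCc2ccccc2)c1 | intermediate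
8 | 1,1-diethoxyethene (ketene diethyl acetal) | C=C(OCC)OCC | starting material
9 | 3,3'-bis{[3,5-bis(benzyloxy)phenoxy](2,3-dichloro-5,6-dicyano-4-hydroxyphenoxy)methyl}-6,6'-bis(benzyloxy)biphenyl (acetal carbons unassigned) | Oc1c(Cl)c(Cl)c(OC(Oc2cc(OCc3ccccc3)cc(OCc3ccccc3)c2)c2ccc(OCc3ccccc3)c(-c3cc(C(Oc4cc(OCc5ccccc5)cc(OCc5ccccc5)c4)Oc4c(C#N)c(C#N)c(O)c(Cl)c4Cl)ccc3OCc3ccccc3)c2)c(C#N)c1C#N | intermediate
10 | 2,2'-[6,6'-bis(benzyloxy)biphenyl-3,3'-diyl]bis[(2S)-5,7-bis(benzyloxy)-4,4-diethoxychroman] | CCOC1(OCC)C[C@@H](c2ccc(OCc3ccccc3)c(-c3cc([C@H]4Oc5cc(OCc6ccccc6)cc(OCc6ccccc6)c5C(OCC)(OCC)C4)ccc3OCc3ccccc3)c2)Oc2cc(OCc3ccccc3)cc(OCc3ccccc3)c21 | intermediate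
11 | 2,2'-[6,6'-bis(benzyloxy)biphenyl-3,3'-diyl]bis[(2S)-5,7-bis(benzyloxy)chroman-4-one] (hexa-O-benzyl (2S,2''S)-3',3'''-binaringenin) | O=C1C[C@@H](c2ccc(OCc3ccccc3)c(-c3cc([C@H]4Oc5cc(OCc6ccccc6)cc(OCc6ccccc6)c5C(=O)C4)ccc3OCc3ccccc3)c2)Oc2cc(OCc3ccccc3)cc(OCc3ccccc3)c21 | intermediate
12 | (2S)-5,7-bis(benzyloxy)-2-{6,6'-bis(benzyloxy)-3'-[(2S)-5,7-bis(benzyloxy)-4-(triethylsilyloxy)-2H-chromen-2-yl]biphenyl-3-yl}chroman-4-one | O=C1C[C@@H](c2ccc(OCc3ccccc3)c(-c3cc([C@H]4Oc5cc(OCc6ccccc6)cc(OCc6ccccc6)c5C(O[Si](CC)(CC)CC)=C4)ccc3OCc3ccccc3)c2)Oc2cc(OCc3ccccc3)cc(OCc3ccccc3)c21 | intermediate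
13 | 3,4-epoxide of 12 (4-triethylsilyloxy oxirane, oxirane oxygen trans to the C2 aryl group) | O=C1C[C@@H](c2ccc(OCc3ccccc3)c(-c3cc([C@H]4Oc5cc(OCc6ccccc6)cc(OCc6ccccc6)c5[C@]7(O[Si](CC)(CC)CC)O[C@H]47)ccc3OCc3ccccc3)c2)Oc2cc(OCc3ccccc3)cc(OCc3ccccc3)c21 | intermediate
14 | 3-O-triethylsilyl ether of 15 ((2R,3R)-3-silyloxy ketone) | O=C1C[C@@H](c2ccc(OCc3ccccc3)c(-c3cc([C@H]4Oc5cc(OCc6ccccc6)cc(OCc6ccccc6)c5C(=O)[C@@H]4O[Si](CC)(CC)CC)ccc3OCc3ccccc3)c2)Oc2cc(OCc3ccccc3)cc(OCc3ccccc3)c21 | intermediate
15 | (2S)-5,7-bis(benzyloxy)-2-{6,6'-bis(benzyloxy)-3'-[(2R,3R)-5,7-bis(benzyloxy)-3-hydroxy-4-oxochroman-2-yl]biphenyl-3-yl}chroman-4-one | O=C1C[C@@H](c2ccc(OCc3ccccc3)c(-c3cc([C@H]4Oc5cc(OCc6ccccc6)cc(OCc6ccccc6)c5C(=O)[C@@H]4O)ccc3OCc3ccccc3)c2)Oc2cc(OCc3ccccc3)cc(OCc3ccccc3)c21 | intermediate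
16 | (2R,3R)-2-{6,6'-dihydroxy-3'-[(2S)-5,7-dihydroxy-4-oxochroman-2-yl]biphenyl-3-yl}-3,5,7-trihydroxychroman-4-one (CNP0201582.1) | O=C1C[C@@H](c2ccc(O)c(-c3cc([C@H]4Oc5cc(O)cc(O)c5C(=O)[C@@H]4O)ccc3O)c2)Oc2cc(O)cc(O)c21 | target

**Summary**
Total step count: 8. Longest linear sequence: 8 steps (1 to 16).

Steps most likely to fail:

Step 5 (proposed method). What may go wrong: ionisation of the DDQH acetal without the catalyst and hence poor facial selectivity at C2; intermolecular Friedel–Crafts alkylation leading to oligomers; dealkylation or deprotonation of the dialkoxycarbenium ion before ring closure; over-oxidation to the flavone level by excess DDQ. Fallback with known chemistry, setting out from 4 and coming back at 11: Claisen–Schmidt condensation of 4 with two equivalents of commercial 1-[2,4-bis(benzyloxy)-6-hydroxyphenyl]ethanone (KOH, EtOH/THF) should give the bis(2'-hydroxychalcone) F1. Oxidative cyclisation with catalytic I2 in DMSO at 120 °C gives the bis(flavone) F2. Asymmetric hydrogenation of the flavone C2=C3 bonds with [Ru(cod)(2-methylallyl)2] and a chiral N-heterocyclic carbene ligand under H2 sets both C2 centres and gives the (2S,2''S)-bis(flavan-4-ol) F3, whose carbinol configuration is irrelevant. Dess–Martin periodinane then returns the ketones of 11.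

Step 6. What may go wrong: over-silylation together with incomplete conversion (statistical distribution), and silyl triflate-promoted ionisation of the C2–O1 bond with loss of configuration at C2. Fallback, setting out from 2 and coming back at 15, in which the two units are differentiated as monomers before the biaryl bond exists: 2 is reduced with NaBH4 to (4-(benzyloxy)-3-bromophenyl)methanol F4 and etherified with 6 under Mitsunobu conditions to the bromo benzyl aryl ether F5. The one-flask protocol of step 5, run once on this monomer, should pass through the DDQH acetal F6 and the diethyl ketal F7 to the (2S)-3'-bromoflavanone F8. One portion of F8 is silylated exhaustively (TESOTf in excess, Et3N) to the enol ether F9 and oxidised with DMDO through the silyloxy oxirane F10 and the 3-silyloxy ketone F11 to the (2R,3R)-3'-bromo-3-hydroxyflavanone F12, so that no statistical step remains. The other portion is converted with hexamethylditin and Pd(PPh3)4 in toluene into the arylstannane F13. A base-free Stille coupling of F13 with F12 (Pd2(dba)3, AsPh3, CuI, NMP, 60 °C) should then give 15 without exposing either unit to base.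

Step 7. What may go wrong: unselective oxygen transfer to the benzylic CH2 groups and the electron-rich rings, and incomplete facial selectivity of the epoxidation. Fallback, setting out from 12 and coming back at 15: catalytic OsO4 with N-methylmorpholine N-oxide in acetone/water should dihydroxylate the C3=C4 enol ether bond of 12 from the face anti to the C2 aryl group, and the resulting hemiketal collapses with loss of triethylsilanol directly to 15; no compound outside the list is made (F0).

**Further compounds**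
F1 | step 5 | 3,3'-bis{(E)-3-[2,4-bis(benzyloxy)-6-hydroxyphenyl]-3-oxoprop-1-enyl}-6,6'-bis(benzyloxy)biphenyl | O=C(/C=C/c1ccc(OCc2ccccc2)c(-c2cc(/C=C/C(=O)c3c(O)cc(OCc4ccccc4)cc3OCc3ccccc3)ccc2OCc2ccccc2)c1)c1c(O)cc(OCc2ccccc2)cc1OCc1ccccc1
F2 | step 5 | 2,2'-[6,6'-bis(benzyloxy)biphenyl-3,3'-diyl]bis[5,7-bis(benzyloxy)-4H-chromen-4-one] | O=c1cc(-c2ccc(OCc3ccccc3)c(-c3cc(-c4cc(=O)c5c(OCc6ccccc6)cc(OCc6ccccc6)cc5o4)ccc3OCc3ccccc3)c2)oc2cc(OCc3ccccc3)cc(OCc3ccccc3)c12
F3 | step 5 | 2,2'-[6,6'-bis(benzyloxy)biphenyl-3,3'-diyl]bis[(2S)-5,7-bis(benzyloxy)chroman-4-ol] (C4 unassigned) | OC1C[C@@H](c2ccc(OCc3ccccc3)c(-c3cc([C@H]4Oc5cc(OCc6ccccc6)cc(OCc6ccccc6)c5C(O)C4)ccc3OCc3ccccc3)c2)Oc2cc(OCc3ccccc3)cc(OCc3ccccc3)c21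
F4 | step 6 | (4-(benzyloxy)-3-bromophenyl)methanol | OCc1ccc(OCc2ccccc2)c(Br)c1
F5 | step 6 | 1,3-bis(benzyloxy)-5-{[4-(benzyloxy)-3-bromobenzyl]oxy}benzene | Brc1cc(COc2cc(OCc3ccccc3)cc(OCc3ccccc3)c2)ccc1OCc1ccccc1
F6 | step 6 | DDQH acetal of F5 (acetal carbon unassigned) | N#Cc1c(C#N)c(OC(Oc2cc(OCc3ccccc3)cc(OCc3ccccc3)c2)c2ccc(OCc3ccccc3)c(Br)c2)c(Cl)c(Cl)c1O
F7 | step 6 | (2S)-5,7-bis(benzyloxy)-2-[4-(benzyloxy)-3-bromophenyl]-4,4-diethoxychroman | CCOC1(OCC)C[C@@H](c2ccc(OCc3ccccc3)c(Br)c2)Oc2cc(OCc3ccccc3)cc(OCc3ccccc3)c21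
F8 | step 6 | (2S)-5,7-bis(benzyloxy)-2-[4-(benzyloxy)-3-bromophenyl]chroman-4-one | O=C1C[C@@H](c2ccc(OCc3ccccc3)c(Br)c2)Oc2cc(OCc3ccccc3)cc(OCc3ccccc3)c21
F9 | step 6 | (2S)-5,7-bis(benzyloxy)-2-[4-(benzyloxy)-3-bromophenyl]-4-(triethylsilyloxy)-2H-chromene | CC[Si](CC)(CC)OC1=C[C@@H](c2ccc(OCc3ccccc3)c(Br)c2)Oc2cc(OCc3ccccc3)cc(OCc3ccccc3)c21
F10 | step 6 | 3,4-epoxide of F9 (oxirane oxygen trans to the C2 aryl group) | Brc1cc([C@H]2Oc3cc(OCc4ccccc4)cc(OCc4ccccc4)c3[C@]5(O[Si](CC)(CC)CC)O[C@H]25)ccc1OCc1ccccc1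
F11 | step 6 | (2R,3R)-5,7-bis(benzyloxy)-2-[4-(benzyloxy)-3-bromophenyl]-3-(triethylsilyloxy)chroman-4-one | Brc1cc([C@H]2Oc3cc(OCc4ccccc4)cc(OCc4ccccc4)c3C(=O)[C@@H]2O[Si](CC)(CC)CC)ccc1OCc1ccccc1
F12 | step 6 | (2R,3R)-5,7-bis(benzyloxy)-2-[4-(benzyloxy)-3-bromophenyl]-3-hydroxychroman-4-one | Brc1cc([C@H]2Oc3cc(OCc4ccccc4)cc(OCc4ccccc4)c3C(=O)[C@@H]2O)ccc1OCc1ccccc1
F13 | step 6 | (2S)-5,7-bis(benzyloxy)-2-[4-(benzyloxy)-3-(trimethylstannyl)phenyl]chroman-4-one | C[Sn](C)(C)c1cc([C@H]2Oc3cc(OCc4ccccc4)cc(OCc4ccccc4)c3C(=O)C2)ccc1OCc1ccccc1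
F0 | step 7 | none | none
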